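## Retrosynthetic overview

1. The tetronic acid is the only ring that is built (the furan is bought as 3-bromofuran). It is closed last by Dieckmann condensation (C3–C4) of an (E)-enol propanoate of an α-keto ester.
2. That enol ester (C5=C6, E) comes from the C6 aldehyde and a new Still–Gennari-type α-acyloxy phosphonate.
3. The skipped diene is cut at C12–C13: Pd-catalysed allylation of an (E)-alkenylalane (Zr-catalysed carboalumination of a terminal alkyne, which sets C11=C12) with an (E)-allylic acetate.
4. Alkyne fragment: (S)-2-methylhept-6-yn-1-ol from propanal by prolinol-ether-catalysed Michael addition to 1,1-bis(phenylsulfonyl)ethene (sets C7), then propargylation at the sulfone carbon and desulfonylation.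
5. Allylic acetate fragment: geranyl acetate (ozonolysis of the remote alkene) plus 3-furyllithium; both carbinols are oxidised together after the coupling.

Numbering used for the target: ring O1, C2(=O), C3(Me), C4(OH), C5; chain C6 (=CH) to C18 (C=O).

Assumption: the SMILES is read as (5E) at the exocyclic alkene (side chain cis to C4–OH), (E,E) in the chain and (S) at the methine C7.

## Route

Step 1
Reactants: 1 propanal; 2 1,1-bis(phenylsulfonyl)ethene
Product: 4 (2S)-2-methyl-4,4-bis(phenylsulfonyl)butan-1-ol, via Michael adduct aldehyde 3 (not isolated)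
Conditions: 1 (3 equiv), (R)-2-{bis[3,5-bis(trifluoromethyl)phenyl][(trimethylsilyl)oxy]methyl}pyrrolidine (10 mol %), CHCl3, 0 °C; then NaBH4, MeOH, 0 °C
Reagents that add atoms: none
Why: Enamine-catalysed (Hayashi–Jørgensen type) Michael addition; the (R)-diarylprolinol silyl ether forms the anti (E)-enamine of propanal and shields one face, so the vinyl bis-sulfone adds to the open face to give the (S)-α-methyl aldehyde, which is reduced in the same flask before it can epimerise.

Step 2
Reactants: 4 (2S)-2-methyl-4,4-bis(phenylsulfonyl)butan-1-ol; 5 propargyl bromide (3-bromoprop-1-yne)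
Product: 6 (2S)-2-methyl-4,4-bis(phenylsulfonyl)hept-6-yn-1-ol
Conditions: K2CO3 (2 equiv), DMF, 40 °C
Reagents that add atoms: none
Why: Carbonate deprotonates only the bis-sulfonyl methine (pKa about 12), and the soft carbanion is C-alkylated by SN2 at the propargylic bromide while the free primary alcohol and the remote stereocentre are untouched.

Step 3
Reactants: 6 (2S)-2-methyl-4,4-bis(phenylsulfonyl)hept-6-yn-1-ol
Product: 7 (2S)-2-methylhept-6-yn-1-ol
Conditions: Mg turnings (10 equiv), MeOH, 50 °C
Reagents that add atoms: none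
Why: Reductive desulfonylation by single-electron transfer from magnesium cleaves both C–S bonds and methanol protonates the carbanions; the isolated terminal alkyne and the alcohol are inert to Mg/MeOH.

Step 4
Reactants: 8 geranyl acetate [(2E)-3,7-dimethylocta-2,6-dien-1-yl acetate]
Product: 9 (2E)-3-methyl-6-oxohex-2-en-1-yl acetate
Conditions: O3 (1.0 equiv), CH2Cl2–pyridine, −78 °C; then Me2S, −78 °C to rt
Reagents that add atoms: ozone, [O-][O+]=O
Why: Chemoselective ozonolysis; the electron-rich remote 6,7-alkene reacts much faster than the 2,3-alkene deactivated by the allylic acetate, and reductive work-up gives the aldehyde with the (E)-allylic acetate intact.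

Step 5
Reactants: 9 (2E)-3-methyl-6-oxohex-2-en-1-yl acetate; 10 3-bromofuran
Product: 13 (2E)-6-(furan-3-yl)-3-methyl-6-[(trimethylsilyl)oxy]hex-2-en-1-yl acetate (racemic at C6), via 3-furyllithium 11 (not isolated), via lithium alkoxide adduct 12 (not isolated)
Conditions: 10, n-BuLi (1.05 equiv), THF, −78 °C; then 9, −78 °C; then Me3SiCl, −78 to 0 °C
Reagents that add atoms: chlorotrimethylsilane, C[Si](C)(C)Cl
Why: Bromine–lithium exchange gives 3-furyllithium (kept at −78 °C so it does not isomerise to the 2-lithio species), which adds 1,2 to the aldehyde far faster than to the acetate, and in situ O-silylation masks the carbinol; its racemic centre is erased at step 7.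

Step 6
Reactants: 7 (2S)-2-methylhept-6-yn-1-ol; 13 (2E)-6-(furan-3-yl)-3-methyl-6-[(trimethylsilyl)oxy]hex-2-en-1-yl acetate
Product: 16 (4E,7E,12S)-1-(furan-3-yl)-4,8,12-trimethyltrideca-4,7-diene-1,13-diol (1:1 epimers at C1), via alkenylalane 14 (not isolated), via coupled silyl ether 15 (not isolated)
Conditions: 7, Me3Al (3 equiv), Cp2ZrCl2 (25 mol %), CH2Cl2, 0 °C to rt; volatiles removed; 13, Pd(PPh3)4 (5 mol %), THF, 0 °C to rt; aq. Rochelle salt; then K2CO3 (cat.), MeOH, rt
Reagents that add atoms: trimethylaluminium, C[Al](C)C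
Why: Negishi Zr-catalysed carboalumination adds Me and Al syn across the alkyne (Me on the internal carbon), and Negishi Pd-catalysed alkenyl–allyl coupling at the primary allyl terminus keeps both alkene geometries, giving the (E,E)-1,4-diene; the silyl ether prevents Pd-mediated cyclisation of the carbinol onto the π-allyl and is removed by K2CO3/MeOH.

Step 7
Reactants: 16 (4E,7E,12S)-1-(furan-3-yl)-4,8,12-trimethyltrideca-4,7-diene-1,13-diol
Product: 17 (2S,6E,9E)-13-(furan-3-yl)-2,6,10-trimethyl-13-oxotrideca-6,9-dienal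
Conditions: Dess–Martin periodinane (3 equiv), NaHCO3, CH2Cl2, 0 °C to rt
Reagents that add atoms: none
Why: Dess–Martin oxidation takes the primary alcohol to the aldehyde and the furyl carbinol to the ketone in one operation under buffered conditions that do not epimerise the α-methyl aldehyde; both carbinol epimers converge.

Step 8
Reactants: 18 bis(2,2,2-trifluoroethyl) phosphite; 19 ethyl glyoxylate; 20 propanoyl chloride
Product: 22 ethyl 2-[bis(2,2,2-trifluoroethoxy)phosphoryl]-2-(propanoyloxy)acetate, via hydroxyphosphonate 21 (not isolated)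
Conditions: 18, 19, Et3N (5 mol %), CH2Cl2, 0 °C; then pyridine, 20, 0 °C to rt
Reagents that add atoms: none
Why: Pudovik addition of the P–H phosphite to the aldehyde followed by O-acylation, the way the dialkyl 2-acyloxy-2-phosphonoacetates are made; acylation at 0 °C outruns phospha-Brook rearrangement of the α-hydroxyphosphonate.

Step 9
Reactants: 17 (2S,6E,9E)-13-(furan-3-yl)-2,6,10-trimethyl-13-oxotrideca-6,9-dienal; 22 ethyl 2-[bis(2,2,2-trifluoroethoxy)phosphoryl]-2-(propanoyloxy)acetate
Product: 23 ethyl (2E,4S,8E,11E)-15-(furan-3-yl)-4,8,12-trimethyl-15-oxo-2-(propanoyloxy)pentadeca-2,8,11-trienoate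
Conditions: 22 (1.3 equiv), KHMDS (1.25 equiv), 18-crown-6 (3 equiv), THF, −78 °C; then 17, −78 °C
Reagents that add atoms: none
Why: Proposed new method: a Still–Gennari-type Horner–Wadsworth–Emmons reagent carrying an α-acyloxy group, designed to give the contra-thermodynamic (E)-enol ester of an α-keto ester: the electron-poor P(OCH2CF3)2 group with K+/18-crown-6 should make addition irreversible and oxaphosphetane collapse fast, so the kinetically preferred adduct (the one that puts the aldehyde substituent cis to CO2R in Still–Gennari and Ando olefinations, α-alkyl and α-fluoro reagents included) goes straight to the alkene with the chain cis to CO2Et and trans to the acyloxy oxygen; the closest known reactions are Still–Gennari/Ando olefination and the HWE reaction of dialkyl 2-acyloxy-2-phosphonoacetates, which gives mainly the opposite (Z) enol ester; the weakly basic anion reacts with the aldehyde only and leaves the aryl ketone and the α-stereocentre alone.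

Step 10
Reactants: 23 ethyl (2E,4S,8E,11E)-15-(furan-3-yl)-4,8,12-trimethyl-15-oxo-2-(propanoyloxy)pentadeca-2,8,11-trienoate
Product: 24 (5E)-5-[(2S,6E,9E)-13-(furan-3-yl)-2,6,10-trimethyl-13-oxotrideca-6,9-dien-1-ylidene]-4-hydroxy-3-methylfuran-2(5H)-one
Conditions: LiHMDS (3.3 equiv), THF, −78 to −30 °C; cold 1 M HCl to pH 3; light excluded
Reagents that add atoms: none
Why: Dieckmann (intramolecular Claisen) condensation; the enolate of the enol propanoate attacks the neighbouring ethyl ester 5-exo-trig and expels ethoxide to give the 3-methyltetronate anion, and because the C5=C6 bond and C7 take no part, the E geometry and the (S) centre are carried into the ring (the extra base covers the ketone α-position and the acidic product).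

## Compound list

1 | propanal | CCC=O | starting material
2 | 1,1-bis(phenylsulfonyl)ethene | C=C(S(=O)(=O)c1ccccc1)S(=O)(=O)c1ccccc1 | starting material
3 | (2S)-2-methyl-4,4-bis(phenylsulfonyl)butanal (not isolated) | O=C[C@@H](C)CC(S(=O)(=O)c1ccccc1)S(=O)(=O)c1ccccc1 | intermediate
4 | (2S)-2-methyl-4,4-bis(phenylsulfonyl)butan-1-ol | OC[C@@H](C)CC(S(=O)(=O)c1ccccc1)S(=O)(=O)c1ccccc1 | intermediate
5 | propargyl bromide (3-bromoprop-1-yne) | C#CCBr | starting material
6 | (2S)-2-methyl-4,4-bis(phenylsulfonyl)hept-6-yn-1-ol | OC[C@@H](C)CC(CC#C)(S(=O)(=O)c1ccccc1)S(=O)(=O)c1ccccc1 | intermediate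
7 | (2S)-2-methylhept-6-yn-1-ol | OC[C@@H](C)CCCC#C | intermediate
8 | geranyl acetate, (2E)-3,7-dimethylocta-2,6-dien-1-yl acetate | CC(C)=CCC/C(C)=C/COC(C)=O | starting material
9 | (2E)-3-methyl-6-oxohex-2-en-1-yl acetate | O=CCC/C(C)=C/COC(C)=O | intermediate
10 | 3-bromofuran | Brc1ccoc1 | starting material
11 | 3-furyllithium (not isolated) | [Li]c1ccoc1 | intermediate
12 | lithium (4E)-6-acetoxy-1-(furan-3-yl)-4-methylhex-4-en-1-olate, racemic (not isolated) | [Li]OC(CC/C(C)=C/COC(C)=O)c1ccoc1 | intermediate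
13 | (2E)-6-(furan-3-yl)-3-methyl-6-[(trimethylsilyl)oxy]hex-2-en-1-yl acetate, racemic | C[Si](C)(C)OC(CC/C(C)=C/COC(C)=O)c1ccoc1 | intermediate
14 | dimethyl{(1E,6S)-7-[(dimethylalumanyl)oxy]-2,6-dimethylhept-1-en-1-yl}alumane (not isolated) | C[Al](C)OC[C@@H](C)CCC/C(C)=C/[Al](C)C | intermediate
15 | (2S,6E,9E)-13-(furan-3-yl)-2,6,10-trimethyl-13-[(trimethylsilyl)oxy]trideca-6,9-dien-1-ol, C13 epimers (not isolated) | OC[C@@H](C)CCC/C(C)=C/C/C=C(\C)CCC(O[Si](C)(C)C)c1ccoc1 | intermediate
16 | (4E,7E,12S)-1-(furan-3-yl)-4,8,12-trimethyltrideca-4,7-diene-1,13-diol, C1 epimers | OC[C@@H](C)CCC/C(C)=C/C/C=C(\C)CCC(O)c1ccoc1 | intermediate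
17 | (2S,6E,9E)-13-(furan-3-yl)-2,6,10-trimethyl-13-oxotrideca-6,9-dienal | O=C[C@@H](C)CCC/C(C)=C/C/C=C(\C)CCC(=O)c1ccoc1 | intermediate
18 | bis(2,2,2-trifluoroethyl) phosphite | O=[PH](OCC(F)(F)F)OCC(F)(F)F | starting material
19 | ethyl glyoxylate | CCOC(=O)C=O | starting material
20 | propanoyl chloride | CCC(=O)Cl | starting material
21 | ethyl 2-[bis(2,2,2-trifluoroethoxy)phosphoryl]-2-hydroxyacetate (not isolated) | CCOC(=O)C(O)P(=O)(OCC(F)(F)F)OCC(F)(F)F | intermediate
22 | ethyl 2-[bis(2,2,2-trifluoroethoxy)phosphoryl]-2-(propanoyloxy)acetate | CCOC(=O)C(OC(=O)CC)P(=O)(OCC(F)(F)F)OCC(F)(F)F | intermediate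
23 | ethyl (2E,4S,8E,11E)-15-(furan-3-yl)-4,8,12-trimethyl-15-oxo-2-(propanoyloxy)pentadeca-2,8,11-trienoate | CCOC(=O)/C(OC(=O)CC)=C\[C@@H](C)CCC/C(C)=C/C/C=C(\C)CCC(=O)c1ccoc1 | intermediate
24 | (5E)-5-[(2S,6E,9E)-13-(furan-3-yl)-2,6,10-trimethyl-13-oxotrideca-6,9-dien-1-ylidene]-4-hydroxy-3-methylfuran-2(5H)-one | CC1=C(O)/C(=C\[C@@H](C)CCC/C(C)=C/C/C=C(\C)CCC(=O)c2ccoc2)OC1=O | target

## Step count and risks

Total step count: 10 (one-pot sequences counted once). Longest linear sequence: 7 steps (1, 2, 3, 6, 7, 9, 10).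

**Step 9 (the new olefination) is the most likely to fail.** The E/Z ratio of the enol ester is untested and could be poor. The fallback is known chemistry, sets out from 17 and comes back at 24. 3-Methyltetronic acid is O-methylated (Me2SO4, K2CO3, acetone) to 4-methoxy-3-methylfuran-2(5H)-one F1. Its C5-lithio derivative (LDA, THF, −78 °C) adds to the aldehyde of 17 (vinylogous aldol; the aryl ketone is left alone at −78 °C) to give 5-[(1R,2S,6E,9E)-13-(furan-3-yl)-1-hydroxy-2,6,10-trimethyl-13-oxotrideca-6,9-dien-1-yl]-4-methoxy-3-methylfuran-2(5H)-one F2 as C5/C1′ diastereomers. The (5R\*,1′R\*) pair is separated and dehydrated by stereospecific anti-elimination under Mitsunobu conditions (PPh3, DEAD, THF), which places the chain cis to C4 and gives the (E)-ylidene methyl tetronate, (5E)-5-[(2S,6E,9E)-13-(furan-3-yl)-2,6,10-trimethyl-13-oxotrideca-6,9-dien-1-ylidene]-4-methoxy-3-methylfuran-2(5H)-one F3. The (5R\*,1′S\*) pair is set aside. SN2 O-demethylation (LiCl, DMF, 60 °C, dark) then gives 24.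

**Step 10 (Dieckmann closure) is second.** The ketone enolate formed by the excess base may interfere, and γ-deprotonation at C7 of the enol ester would erode both geometry and configuration. The fallback sets out from 16 and comes back at 24. Only the primary alcohol of 16 is oxidised (TEMPO cat., PhI(OAc)2, CH2Cl2) to (2S,6E,9E)-13-(furan-3-yl)-13-hydroxy-2,6,10-trimethyltrideca-6,9-dienal F4. This is olefinated with 22 as in step 9 to ethyl (2E,4S,8E,11E)-15-(furan-3-yl)-15-hydroxy-4,8,12-trimethyl-2-(propanoyloxy)pentadeca-2,8,11-trienoate F5. LiHMDS (2.5 equiv, −78 °C), with no ketone α-protons now present, closes the ring to (5E)-5-[(2S,6E,9E)-13-(furan-3-yl)-13-hydroxy-2,6,10-trimethyltrideca-6,9-dien-1-ylidene]-4-hydroxy-3-methylfuran-2(5H)-one F6, and MnO2 (CH2Cl2) oxidises the furyl carbinol to give 24. If geometry is lost in the ring closure itself, the step 9 fallback, which has the ring in place before the alkene is made, is used instead.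

**Step 6 (one-pot carboalumination and Pd allylation) is third.** The alane may couple poorly with the functionalised allylic acetate, or attack the silyl ether or furan. The fallback sets out from alkenylalane 14 (made from 7 as in step 6) and comes back at 16. The alane is quenched with I2 (THF, −30 °C) to (2S,6E)-7-iodo-2,6-dimethylhept-6-en-1-ol F7, which is purified. Miyaura borylation (B2pin2, PdCl2(dppf), KOAc, dioxane) gives (2S,6E)-2,6-dimethyl-7-(4,4,5,5-tetramethyl-1,3,2-dioxaborolan-2-yl)hept-6-en-1-ol F8. Suzuki–Miyaura alkenyl–allyl coupling with acetate 13 (Pd(PPh3)4, K3PO4, THF–H2O) gives 15, and K2CO3/MeOH then gives 16.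

## Further compounds

F1 | step 9 | 4-methoxy-3-methylfuran-2(5H)-one | COC1=C(C)C(=O)OC1
F2 | step 9 | 5-[(1R,2S,6E,9E)-13-(furan-3-yl)-1-hydroxy-2,6,10-trimethyl-13-oxotrideca-6,9-dien-1-yl]-4-methoxy-3-methylfuran-2(5H)-one, (5R\*,1′R\*) pair, (5R,1′R) member shown | COC1=C(C)C(=O)O[C@@H]1[C@H](O)[C@@H](C)CCC/C(C)=C/C/C=C(\C)CCC(=O)c1ccoc1
F3 | step 9 | (5E)-5-[(2S,6E,9E)-13-(furan-3-yl)-2,6,10-trimethyl-13-oxotrideca-6,9-dien-1-ylidene]-4-methoxy-3-methylfuran-2(5H)-one | COC1=C(C)C(=O)O/C1=C/[C@@H](C)CCC/C(C)=C/C/C=C(\C)CCC(=O)c1ccoc1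
F4 | step 10 | (2S,6E,9E)-13-(furan-3-yl)-13-hydroxy-2,6,10-trimethyltrideca-6,9-dienal, C13 epimers | O=C[C@@H](C)CCC/C(C)=C/C/C=C(\C)CCC(O)c1ccoc1
F5 | step 10 | ethyl (2E,4S,8E,11E)-15-(furan-3-yl)-15-hydroxy-4,8,12-trimethyl-2-(propanoyloxy)pentadeca-2,8,11-trienoate, C15 epimers | CCOC(=O)/C(OC(=O)CC)=C\[C@@H](C)CCC/C(C)=C/C/C=C(\C)CCC(O)c1ccoc1
F6 | step 10 | (5E)-5-[(2S,6E,9E)-13-(furan-3-yl)-13-hydroxy-2,6,10-trimethyltrideca-6,9-dien-1-ylidene]-4-hydroxy-3-methylfuran-2(5H)-one, C13′ epimers | CC1=C(O)/C(=C\[C@@H](C)CCC/C(C)=C/C/C=C(\C)CCC(O)c2ccoc2)OC1=O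
F7 | step 6 | (2S,6E)-7-iodo-2,6-dimethylhept-6-en-1-ol | OC[C@@H](C)CCC/C(C)=C/I
F8 | step 6 | (2S,6E)-2,6-dimethyl-7-(4,4,5,5-tetramethyl-1,3,2-dioxaborolan-2-yl)hept-6-en-1-ol | OC[C@@H](C)CCC/C(C)=C/B1OC(C)(C)C(C)(C)O1
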